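**Retrosynthetic overview** (prostanoid locants: C1 = ester carbon, ring = C8–C12, C20 = terminal methyl)
1. Endgame: the C12 hydroxyl is released from its 2-naphthylmethyl ether; the C10 bromide comes from a C10 enol (diosphenol) by way of the enol triflate and the vinylstannane.
2. Key disconnection: the cyclopentenone is cut at C9–C10 and C8–C12 into an axially chiral α-lithio alkoxyallene (C1–C9) and an (E)-β-alkoxy enamide (C10–C20); carbonyl addition followed by a conrotatory 4π ring closure makes both bonds in one operation.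
3. Enabling feature: in the ring the C9 carbonyl sits next to the sp2 carbon C8 of the exocyclic C7=C8 alkene (an oxygenated allene C7=C8=C9–O in disguise) and is 1,4-related to the oxygenated quaternary C12, so C8–C9(O)–C10–C11–C12(O) is a 1,4-dioxygenated pentadienyl cation.
4. Stereochemistry: C4 by asymmetric transfer hydrogenation; the allene axis by anti-SN2′ opening of a C2-symmetric propargylic acetal; the axis is carried to C12 and to the (7Z)-alkene in the key step; (14Z,17Z) comes from commercial (3Z,6Z)-nona-3,6-dien-1-ol.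
5. Ring order: a temporary oxolane ortho-lactone (masks the C1 ester and the C4 hydroxyl together, steps 2–3) and a temporary dioxane acetal (step 5) come first; the only carbocycle, the cyclopentenone, is formed in step 13, where the ortho-lactone is opened again.

Key step: step 13

Assumption: the copper-catalysed opening of the dioxane 12 is taken to follow the anti-SN2′ course; step 5 is written for the diol enantiomer that leads to the (aR)-allene.

**Route**

Step 1
Reactants: 1 methyl 4-chloro-4-oxobutanoate; 2 bis(trimethylsilyl)acetylene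
Product: 3 methyl 4-oxo-6-(trimethylsilyl)hex-5-ynoate
Conditions: AlCl3, CH2Cl2, 0 °C
Reagents that add atoms: none
Why: Friedel–Crafts-type acylation of the bis-silylated alkyne, in which the acylium ion replaces one silyl group by ipso substitution and the methyl ester is left untouched.

Step 2
Reactants: 3 methyl 4-oxo-6-(trimethylsilyl)hex-5-ynoate
Product: 5 (5S)-5-[(trimethylsilyl)ethynyl]oxolan-2-one, via hydroxy ester 4 (not isolated)
Conditions: RuCl[(S,S)-TsDPEN](p-cymene) (1 mol%), i-PrOH, rt; then TsOH (cat.), CH2Cl2, rt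
Reagents that add atoms: none
Why: Noyori asymmetric transfer hydrogenation of an alkynyl ketone, in which the alkyne takes the place of the aryl group in the catalyst model so that the (S,S)-ligand should give the (S)-carbinol, followed by acid-catalysed lactonisation of the γ-hydroxy ester.

Step 3
Reactants: 5 (5S)-5-[(trimethylsilyl)ethynyl]oxolan-2-one
Product: 8 (5S)-5-ethynyl-2,2-dimethoxyoxolane, via lactonium salt 6 (not isolated), via silylated ortho-lactone 7 (not isolated)
Conditions: Me3OBF4, CH2Cl2, rt; then NaOMe, MeOH, −78 °C → rt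
Reagents that add atoms: trimethyloxonium tetrafluoroborate C[O+](C)C.F[B-](F)(F)F; sodium methoxide C[O-].[Na+]
Why: Meerwein O-methylation of the lactone carbonyl gives the dialkoxycarbenium salt, methoxide adds to its carbon to give the cyclic ortho ester, and the same methoxide–methanol medium removes the alkynyl silyl group without touching the stereocentre.

Step 4
Reactants: 8 (5S)-5-ethynyl-2,2-dimethoxyoxolane
Product: 10 (5S)-5-[(E)-2-iodoethenyl]-2,2-dimethoxyoxolane, via alkenylzirconocene chloride 9 (not isolated)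
Conditions: Cp2Zr(H)Cl, THF, rt; then I2, 0 °C
Reagents that add atoms: iodine II
Why: Hydrozirconation with the Schwartz reagent adds Zr–H syn across the terminal alkyne with zirconium at the terminal carbon, and iodine cleaves the C–Zr bond with retention to give the (E)-vinyl iodide.

Step 5
Reactants: 11 3,3-diethoxyprop-1-yne
Product: 12 2-ethynyl-trans-4,6-dimethyl-1,3-dioxane
Conditions: anti-pentane-2,4-diol (enantiomer chosen for the axial configuration of 15), PPTS (cat.), benzene, 60 °C, removal of EtOH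
Reagents that add atoms: anti-pentane-2,4-diol CC(O)CC(C)O
Why: Acid-catalysed transacetalisation driven by removal of ethanol; the C2-symmetric diol keeps the acetal carbon non-stereogenic and places the chiral information next to both C–O bonds.

Step 6
Reactants: 10 (5S)-5-[(E)-2-iodoethenyl]-2,2-dimethoxyoxolane; 12 2-ethynyl-trans-4,6-dimethyl-1,3-dioxane
Product: 15 anti-4-{[(aR,4E)-5-[(2S)-5,5-dimethoxyoxolan-2-yl]penta-1,2,4-trien-1-yl]oxy}pentan-2-ol, via alkenyllithium 13 (not isolated), via alkenylmagnesium bromide 14 (not isolated)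
Conditions: t-BuLi (2 equiv), Et2O, −78 °C; MgBr2·OEt2, −78 → −40 °C; then 12, CuBr·SMe2 (10 mol%), −40 → 0 °C; H2O
Reagents that add atoms: none
Why: Iodine–lithium exchange and transmetalation give the alkenyl Grignard reagent, whose copper-catalysed anti-SN2′ substitution of the chiral propargylic acetal (syn-carbocupration, then anti-β-elimination of one of the two diastereotopic alkoxy groups; the alkoxyallene synthesis from acetals) should form the C6–C7 bond and set the allene axis.

Step 7
Reactants: 15 anti-4-{[(aR,4E)-5-[(2S)-5,5-dimethoxyoxolan-2-yl]penta-1,2,4-trien-1-yl]oxy}pentan-2-ol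
Product: 16 (5S)-2,2-dimethoxy-5-[(1E,aR)-5-{[anti-4-methoxypentan-2-yl]oxy}penta-1,3,4-trien-1-yl]oxolane
Conditions: NaH, MeI, THF, 0 °C → rt
Reagents that add atoms: iodomethane CI
Why: Williamson etherification caps the remote hydroxyl so that it cannot trap the cation of the key step; the allenyl ether and the ortho ester are stable to base.

Step 8
Reactants: 17 (3Z,6Z)-nona-3,6-dien-1-ol
Product: 18 (3Z,6Z)-nona-3,6-dienal
Conditions: Dess–Martin periodinane, CH2Cl2, 0 °C, used at once
Reagents that add atoms: none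
Why: Dess–Martin oxidation under neutral conditions should keep the β,γ-unsaturated aldehyde from moving into conjugation.

Step 9
Reactants: 18 (3Z,6Z)-nona-3,6-dienal
Product: 19 (4Z,7Z)-1,1-dibromodeca-1,4,7-triene
Conditions: CBr4, PPh3, Zn, CH2Cl2, 0 °C → rt
Reagents that add atoms: tetrabromomethane BrC(Br)(Br)Br
Why: First stage of the Corey–Fuchs alkyne synthesis, a Wittig-type dibromoolefination with the zinc-generated dibromomethylene ylide under neutral conditions.

Step 10
Reactants: 19 (4Z,7Z)-1,1-dibromodeca-1,4,7-triene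
Product: 21 methyl (5Z,8Z)-undeca-5,8-dien-2-ynoate, via lithium acetylide 20 (not isolated)
Conditions: n-BuLi (2 equiv), THF, −78 °C; then ClCO2Me, −78 → 0 °C
Reagents that add atoms: methyl chloroformate COC(=O)Cl
Why: Second stage of the Corey–Fuchs sequence (bromine–lithium exchange, Fritsch–Buttenberg–Wiechell shift, deprotonation) and C-acylation of the lithium acetylide by the chloroformate.

Step 11
Reactants: 21 methyl (5Z,8Z)-undeca-5,8-dien-2-ynoate
Product: 22 methyl (2E,5Z,8Z)-3-(naphthalen-2-ylmethoxy)undeca-2,5,8-trienoate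
Conditions: naphthalen-2-ylmethanol, PBu3 (10 mol%), CH2Cl2, rt
Reagents that add atoms: naphthalen-2-ylmethanol OCc1ccc2ccccc2c1
Why: Trialkylphosphine-catalysed oxa-Michael addition of an alcohol to a 2-alkynoate (via the β-phosphonium allenolate), which should give the favoured (E)-β-alkoxy enoate with the alkoxy group trans to the ester.

Step 12
Reactants: 22 methyl (2E,5Z,8Z)-3-(naphthalen-2-ylmethoxy)undeca-2,5,8-trienoate
Product: 23 (2E,5Z,8Z)-1-(morpholin-4-yl)-3-(naphthalen-2-ylmethoxy)undeca-2,5,8-trien-1-one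
Conditions: morpholine, i-PrMgCl, THF, −20 → 0 °C
Reagents that add atoms: morpholine C1COCCN1
Why: Aminolysis of the ester by the chloromagnesium amide of morpholine (Weinreb-type amide formation), the hard amide attacking the carbonyl carbon and not the β-alkoxy carbon.

Step 13
Reactants: 16 (5S)-2,2-dimethoxy-5-[(1E,aR)-5-{[anti-4-methoxypentan-2-yl]oxy}penta-1,3,4-trien-1-yl]oxolane; 23 (2E,5Z,8Z)-1-(morpholin-4-yl)-3-(naphthalen-2-ylmethoxy)undeca-2,5,8-trien-1-one
Product: 26 methyl (4S,5E,7Z)-4-hydroxy-7-[(2R)-4-hydroxy-2-(naphthalen-2-ylmethoxy)-2-[(2Z,5Z)-octa-2,5-dien-1-yl]-5-oxocyclopent-3-en-1-ylidene]hept-5-enoate, via lithiated allene 24 (not isolated), via allenyl vinyl ketone 25 (not isolated)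
Conditions: 16, n-BuLi, THF, −78 °C; then 23, −78 → −40 °C; then 1 M HCl, MeOH–H2O, −78 °C (ring closure) → 0 °C (ortho-lactone opening)
Reagents that add atoms: water O
Why: Proposed new method: 16 is lithiated at the oxygen-bearing allene terminus with retention of the axis (24), 24 adds to the morpholine amide 23, and acid turns the tetrahedral adduct into the α-alkoxyallenyl β-alkoxyvinyl ketone 25, whose O-protonated form, a 1,4-dioxygenated pentadienyl cation, closes between the central allene carbon (C8) and the alkoxy-bearing terminus (C12) before water cleaves the resulting O-alkyl oxocarbenium ion to the C9 ketone (loss of the auxiliary alcohol) and opens the ortho-lactone to the hydroxy methyl ester. The closest known reaction type is the allene-ether Nazarov cyclopentannulation of 1-lithio-1-alkoxyallenes with α,β-unsaturated morpholine amides, which forms the same two ring bonds and gives 2-hydroxy-5-alkylidenecyclopent-2-enones; not yet shown are a β-alkoxy-β-alkyl enamide as partner (the closure of an oxygen-terminated pentadienyl cation is, however, the C–C bond-forming event of the Piancatelli rearrangement) and an O-substituent that leaves by hydrolysis instead of as a stabilised cation. The cyclopentenone closes by a conrotatory 4π-electrocyclisation, formally a 5-(enolendo)-exo-trig attack of the enol-ether carbon C8 on the oxocarbenium carbon C12, and the C9–C10 bond comes from the intermolecular 1,2-addition. The quaternary centre C12 is set by axis-to-centre transfer: the alkenyl group on the far allene carbon shields one face of C8 and forces the new bond to form on the other, which fixes the sense of conrotation, and with the (E)-enol ether (naphthylmethoxy outside, side-chain CH2 inside) this sense should give (12R). The same rotation turns the alkenyl group toward the C9 carbonyl, so the exocyclic alkene should form as the kinetic (7Z)-isomer. The step needs carbonyl addition to win over deprotonation of the doubly allylic CH2 and over substitution at the β-alkoxy carbon, and ring closure to be faster than rotation about the C11–C12 bond of the cation; the hard lithium reagent at −78 °C, the stable tetrahedral morpholine adduct and the cold quench are there to secure this.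

Step 14
Reactants: 26 methyl (4S,5E,7Z)-4-hydroxy-7-[(2R)-4-hydroxy-2-(naphthalen-2-ylmethoxy)-2-[(2Z,5Z)-octa-2,5-dien-1-yl]-5-oxocyclopent-3-en-1-ylidene]hept-5-enoate
Product: 27 methyl (4S,5E,7Z)-4-hydroxy-7-[(2R)-2-(naphthalen-2-ylmethoxy)-2-[(2Z,5Z)-octa-2,5-dien-1-yl]-5-oxo-4-{[(trifluoromethyl)sulfonyl]oxy}cyclopent-3-en-1-ylidene]hept-5-enoate
Conditions: PhNTf2, Et3N, CH2Cl2, 0 °C → rt
Reagents that add atoms: N-phenylbis(trifluoromethanesulfonimide) O=S(=O)(N(c1ccccc1)S(=O)(=O)C(F)(F)F)C(F)(F)F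
Why: O-Sulfonylation of the acidic enol of the 1,2-diketone with the mild triflating agent, which should not touch the secondary alcohol.

Step 15
Reactants: 27 methyl (4S,5E,7Z)-4-hydroxy-7-[(2R)-2-(naphthalen-2-ylmethoxy)-2-[(2Z,5Z)-octa-2,5-dien-1-yl]-5-oxo-4-{[(trifluoromethyl)sulfonyl]oxy}cyclopent-3-en-1-ylidene]hept-5-enoate
Product: 28 methyl (4S,5E,7Z)-4-hydroxy-7-[(2R)-2-(naphthalen-2-ylmethoxy)-2-[(2Z,5Z)-octa-2,5-dien-1-yl]-5-oxo-4-(trimethylstannyl)cyclopent-3-en-1-ylidene]hept-5-enoate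
Conditions: Me3SnSnMe3, Pd(PPh3)4 (5 mol%), LiCl, THF, 60 °C
Reagents that add atoms: hexamethylditin C[Sn](C)(C)[Sn](C)(C)C
Why: Palladium-catalysed stannylation of an enol triflate with a distannane (oxidative addition, tin-to-palladium transmetalation, reductive elimination), a known way from a diosphenol to an α-stannyl enone.

Step 16
Reactants: 28 methyl (4S,5E,7Z)-4-hydroxy-7-[(2R)-2-(naphthalen-2-ylmethoxy)-2-[(2Z,5Z)-octa-2,5-dien-1-yl]-5-oxo-4-(trimethylstannyl)cyclopent-3-en-1-ylidene]hept-5-enoate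
Product: 29 methyl (4S,5E,7Z)-7-[(2R)-4-bromo-2-(naphthalen-2-ylmethoxy)-2-[(2Z,5Z)-octa-2,5-dien-1-yl]-5-oxocyclopent-3-en-1-ylidene]-4-hydroxyhept-5-enoate
Conditions: NBS, MeCN, 0 °C, dark
Reagents that add atoms: N-bromosuccinimide O=C1CCC(=O)N1Br
Why: ipso-Bromodestannylation of the vinylstannane, which should be far faster than attack of electrophilic bromine on the isolated (Z)-alkenes.

Step 17
Reactants: 29 methyl (4S,5E,7Z)-7-[(2R)-4-bromo-2-(naphthalen-2-ylmethoxy)-2-[(2Z,5Z)-octa-2,5-dien-1-yl]-5-oxocyclopent-3-en-1-ylidene]-4-hydroxyhept-5-enoate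
Product: 30 methyl (4S,5E,7Z)-7-[(2R)-4-bromo-2-hydroxy-2-[(2Z,5Z)-octa-2,5-dien-1-yl]-5-oxocyclopent-3-en-1-ylidene]-4-hydroxyhept-5-enoate
Conditions: DDQ, CH2Cl2–pH 7 buffer, 0 °C → rt
Reagents that add atoms: none
Why: Oxidative cleavage of the 2-naphthylmethyl ether by DDQ (hydride abstraction at the arylmethyl carbon, then hydrolysis) under buffered conditions that should leave the bromodienone, the skipped diene and the γ-hydroxy ester alone.

**Compound list**
1 | methyl 4-chloro-4-oxobutanoate | COC(=O)CCC(Cl)=O | starting material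
2 | bis(trimethylsilyl)acetylene | C[Si](C)(C)C#C[Si](C)(C)C | starting material
3 | methyl 4-oxo-6-(trimethylsilyl)hex-5-ynoate | COC(=O)CCC(=O)C#C[Si](C)(C)C | intermediate
4 | methyl (4S)-4-hydroxy-6-(trimethylsilyl)hex-5-ynoate | COC(=O)CC[C@H](O)C#C[Si](C)(C)C | intermediate
5 | (5S)-5-[(trimethylsilyl)ethynyl]oxolan-2-one | O=C1CC[C@@H](C#C[Si](C)(C)C)O1 | intermediate
6 | (5S)-2-methoxy-5-[(trimethylsilyl)ethynyl]-4,5-dihydro-3H-furan-1-ium tetrafluoroborate | COC1=[O+][C@H](C#C[Si](C)(C)C)CC1.F[B-](F)(F)F | intermediate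
7 | {[(2S)-5,5-dimethoxyoxolan-2-yl]ethynyl}trimethylsilane | COC1(OC)CC[C@@H](C#C[Si](C)(C)C)O1 | intermediate
8 | (5S)-5-ethynyl-2,2-dimethoxyoxolane | COC1(OC)CC[C@@H](C#C)O1 | intermediate
9 | chlorobis(cyclopentadienyl){(E)-2-[(2S)-5,5-dimethoxyoxolan-2-yl]ethenyl}zirconium | COC1(OC)CC[C@@H](/C=C/[Zr](Cl)(C2C=CC=C2)C2C=CC=C2)O1 | intermediate
10 | (5S)-5-[(E)-2-iodoethenyl]-2,2-dimethoxyoxolane | COC1(OC)CC[C@@H](/C=C/I)O1 | intermediate
11 | 3,3-diethoxyprop-1-yne | C#CC(OCC)OCC | starting material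
12 | 2-ethynyl-trans-4,6-dimethyl-1,3-dioxane (one enantiomer; the diol unit is drawn without its configuration here, in step 5 and in 15, 16, 24 and 25) | C#CC1OC(C)CC(C)O1 | intermediate
13 | {(E)-2-[(2S)-5,5-dimethoxyoxolan-2-yl]ethenyl}lithium | COC1(OC)CC[C@@H](/C=C/[Li])O1 | intermediate
14 | bromo{(E)-2-[(2S)-5,5-dimethoxyoxolan-2-yl]ethenyl}magnesium | COC1(OC)CC[C@@H](/C=C/[Mg]Br)O1 | intermediate
15 | anti-4-{[(aR,4E)-5-[(2S)-5,5-dimethoxyoxolan-2-yl]penta-1,2,4-trien-1-yl]oxy}pentan-2-ol | [H]C(OC(C)CC(C)O)=[C@@]=C([H])/C=C/[C@@H]1CCC(OC)(OC)O1 | intermediate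
16 | (5S)-2,2-dimethoxy-5-[(1E,aR)-5-{[anti-4-methoxypentan-2-yl]oxy}penta-1,3,4-trien-1-yl]oxolane | [H]C(OC(C)CC(C)OC)=[C@@]=C([H])/C=C/[C@@H]1CCC(OC)(OC)O1 | intermediate
17 | (3Z,6Z)-nona-3,6-dien-1-ol | CC/C=C\C/C=C\CCO | starting material
18 | (3Z,6Z)-nona-3,6-dienal | CC/C=C\C/C=C\CC=O | intermediate
19 | (4Z,7Z)-1,1-dibromodeca-1,4,7-triene | CC/C=C\C/C=C\CC=C(Br)Br | intermediate
20 | [(4Z,7Z)-deca-4,7-dien-1-yn-1-yl]lithium | CC/C=C\C/C=C\CC#C[Li] | intermediate
21 | methyl (5Z,8Z)-undeca-5,8-dien-2-ynoate | CC/C=C\C/C=C\CC#CC(=O)OC | intermediate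
22 | methyl (2E,5Z,8Z)-3-(naphthalen-2-ylmethoxy)undeca-2,5,8-trienoate | CC/C=C\C/C=C\C/C(OCc1ccc2ccccc2c1)=C\C(=O)OC | intermediate
23 | (2E,5Z,8Z)-1-(morpholin-4-yl)-3-(naphthalen-2-ylmethoxy)undeca-2,5,8-trien-1-one | CC/C=C\C/C=C\C/C(OCc1ccc2ccccc2c1)=C\C(=O)N1CCOCC1 | intermediate
24 | [(aR,4E)-5-[(2S)-5,5-dimethoxyoxolan-2-yl]-1-{[anti-4-methoxypentan-2-yl]oxy}penta-1,2,4-trien-1-yl]lithium | [Li]C(OC(C)CC(C)OC)=[C@@]=C([H])/C=C/[C@@H]1CCC(OC)(OC)O1 | intermediate
25 | (1E,7E,10Z,13Z)-1-[(2S)-5,5-dimethoxyoxolan-2-yl]-5-{[anti-4-methoxypentan-2-yl]oxy}-8-(naphthalen-2-ylmethoxy)hexadeca-1,3,4,7,10,13-hexaen-6-one, (aR) allene axis | O=C(/C=C(\C/C=C\C/C=C\CC)OCc1ccc2ccccc2c1)C(OC(C)CC(C)OC)=[C@@]=C([H])/C=C/[C@@H]1CCC(OC)(OC)O1 | intermediate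
26 | methyl (4S,5E,7Z)-4-hydroxy-7-[(2R)-4-hydroxy-2-(naphthalen-2-ylmethoxy)-2-[(2Z,5Z)-octa-2,5-dien-1-yl]-5-oxocyclopent-3-en-1-ylidene]hept-5-enoate | CC/C=C\C/C=C\C[C@@]1(OCc2ccc3ccccc3c2)C=C(O)C(=O)/C1=C\C=C\[C@@H](O)CCC(=O)OC | intermediate
27 | methyl (4S,5E,7Z)-4-hydroxy-7-[(2R)-2-(naphthalen-2-ylmethoxy)-2-[(2Z,5Z)-octa-2,5-dien-1-yl]-5-oxo-4-{[(trifluoromethyl)sulfonyl]oxy}cyclopent-3-en-1-ylidene]hept-5-enoate | CC/C=C\C/C=C\C[C@@]1(OCc2ccc3ccccc3c2)C=C(OS(=O)(=O)C(F)(F)F)C(=O)/C1=C\C=C\[C@@H](O)CCC(=O)OC | intermediate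
28 | methyl (4S,5E,7Z)-4-hydroxy-7-[(2R)-2-(naphthalen-2-ylmethoxy)-2-[(2Z,5Z)-octa-2,5-dien-1-yl]-5-oxo-4-(trimethylstannyl)cyclopent-3-en-1-ylidene]hept-5-enoate | CC/C=C\C/C=C\C[C@@]1(OCc2ccc3ccccc3c2)C=C([Sn](C)(C)C)C(=O)/C1=C\C=C\[C@@H](O)CCC(=O)OC | intermediate
29 | methyl (4S,5E,7Z)-7-[(2R)-4-bromo-2-(naphthalen-2-ylmethoxy)-2-[(2Z,5Z)-octa-2,5-dien-1-yl]-5-oxocyclopent-3-en-1-ylidene]-4-hydroxyhept-5-enoate | CC/C=C\C/C=C\C[C@@]1(OCc2ccc3ccccc3c2)C=C(Br)C(=O)/C1=C\C=C\[C@@H](O)CCC(=O)OC | intermediate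
30 | methyl (4S,5E,7Z)-7-[(2R)-4-bromo-2-hydroxy-2-[(2Z,5Z)-octa-2,5-dien-1-yl]-5-oxocyclopent-3-en-1-ylidene]-4-hydroxyhept-5-enoate | CC/C=C\C/C=C\C[C@@]1(O)C=C(Br)C(=O)/C1=C\C=C\[C@@H](O)CCC(=O)OC | target

**Step count and risks**

Total step count: 17. Longest linear sequence: 11 steps (1 → 3 → 5 → 8 → 10 → 15 → 16 → 26 → 27 → 28 → 29 → 30; steps 1, 2, 3, 4, 6, 7, 13, 14, 15, 16, 17).

The three steps most likely to fail:

Step 13 (key step, proposed new method). What may go wrong: the oxygen-stabilised open cation may be too stable to close, the lithiated allene may deprotonate the doubly allylic CH2 of 23 instead of adding, and rotation within the open cation may erode the transfer of the axis to the quaternary carbon. The fallback uses known reactions only; it sets out from vinyl iodide 10 and comes back to the route at the target 30, giving up stereocontrol at the quaternary carbon. Iodine–lithium exchange on 10 (t-BuLi) and formylation with DMF should give (2E)-3-[(2S)-5,5-dimethoxyoxolan-2-yl]prop-2-enal F1. Knoevenagel condensation of F1 with commercial cyclopent-4-ene-1,3-dione (piperidine cat., molecular sieves) should give the symmetrical alkylidene dione 2-{(2E)-3-[(2S)-5,5-dimethoxyoxolan-2-yl]prop-2-en-1-ylidene}cyclopent-4-ene-1,3-dione F2. An allylbarium reagent made from (2Z,5Z)-1-chloroocta-2,5-diene and activated barium at −78 °C (α-selective 1,2-addition with retention of the (Z)-geometry) is added to the carbonyl that lies syn to the vinylic hydrogen, and dilute acid then opens the ortho-lactone. This should give methyl (4S,5E,7Z)-4-hydroxy-7-{(2R)-2-hydroxy-2-[(2Z,5Z)-octa-2,5-dien-1-yl]-5-oxocyclopent-3-en-1-ylidene}hept-5-enoate F3 together with its epimer at the ring carbinol carbon, methyl (4S,5E,7Z)-4-hydroxy-7-{(2S)-2-hydroxy-2-[(2Z,5Z)-octa-2,5-dien-1-yl]-5-oxocyclopent-3-en-1-ylidene}hept-5-enoate F4; the two are diastereomers and are separated by chromatography. Weitz–Scheffer epoxidation of the endocyclic enone of F3 (H2O2, NaOH, MeOH, 0 °C) should give methyl (4S,5E,7Z)-4-hydroxy-7-{4-hydroxy-4-[(2Z,5Z)-octa-2,5-dien-1-yl]-2-oxo-6-oxabicyclo[3.1.0]hexan-3-ylidene}hept-5-enoate F5 (epoxide configuration immaterial), and HBr opening of the epoxy ketone with loss of water from the bromohydrin gives the α-bromo enone 30.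

Step 6. What may go wrong: weak discrimination between the two diastereotopic C–O bonds of the acetal (low axial purity), and ionisation of the ortho ester by the magnesium and copper salts. The fallback sets out from 10 and comes back at step 7, with F9 in place of 15; it forms the C6–C7 bond by cross-coupling and sets the axis by separation instead of by the acetal. Mono-propargylation of (2R,4R)-pentane-2,4-diol (NaH, propargyl bromide) should give (2R,4R)-4-(prop-2-yn-1-yloxy)pentan-2-ol F6. Sonogashira coupling of F6 with 10 (Pd(PPh3)4, CuI, Et3N) should give (2R,4R)-4-({(4E)-5-[(2S)-5,5-dimethoxyoxolan-2-yl]pent-4-en-2-yn-1-yl}oxy)pentan-2-ol F7. Base-mediated propargyl-to-allenyl isomerisation (t-BuOK, THF, 0 °C) should then give the (aR)-allene F9 together with its axial epimer (2R,4R)-4-{[(aS,4E)-5-[(2S)-5,5-dimethoxyoxolan-2-yl]penta-1,2,4-trien-1-yl]oxy}pentan-2-ol F8; these are diastereomers and are separated by chromatography.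

Step 15. What may go wrong: thermal Z-to-E isomerisation of the exocyclic alkene, lactonisation of the γ-hydroxy ester and protodestannylation under the palladium and LiCl conditions at 60 °C. The fallback sets out from triflate 27 and comes back at bromide 29. It is a direct transition-metal-catalysed exchange of the enol triflate for bromide ([Cp*Ru(MeCN)3]OTf cat., LiBr, 1,3-dimethyl-2-imidazolidinone, rt), which avoids tin and heating and replaces steps 15 and 16; new compounds: none F0.

Further compounds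
F1 | step 13 | (2E)-3-[(2S)-5,5-dimethoxyoxolan-2-yl]prop-2-enal | COC1(OC)CC[C@@H](/C=C/C=O)O1
F2 | step 13 | 2-{(2E)-3-[(2S)-5,5-dimethoxyoxolan-2-yl]prop-2-en-1-ylidene}cyclopent-4-ene-1,3-dione | O=C1C=CC(=O)C1=C/C=C/[C@@H]1CCC(OC)(OC)O1
F3 | step 13 | methyl (4S,5E,7Z)-4-hydroxy-7-{(2R)-2-hydroxy-2-[(2Z,5Z)-octa-2,5-dien-1-yl]-5-oxocyclopent-3-en-1-ylidene}hept-5-enoate | CC/C=C\C/C=C\C[C@@]1(O)C=CC(=O)/C1=C\C=C\[C@@H](O)CCC(=O)OC
F4 | step 13 | methyl (4S,5E,7Z)-4-hydroxy-7-{(2S)-2-hydroxy-2-[(2Z,5Z)-octa-2,5-dien-1-yl]-5-oxocyclopent-3-en-1-ylidene}hept-5-enoate | CC/C=C\C/C=C\C[C@]1(O)C=CC(=O)/C1=C\C=C\[C@@H](O)CCC(=O)OC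
F5 | step 13 | methyl (4S,5E,7Z)-4-hydroxy-7-{4-hydroxy-4-[(2Z,5Z)-octa-2,5-dien-1-yl]-2-oxo-6-oxabicyclo[3.1.0]hexan-3-ylidene}hept-5-enoate | CC/C=C\C/C=C\C[C@@]1(O)C2OC2C(=O)/C1=C\C=C\[C@@H](O)CCC(=O)OC
F6 | step 6 | (2R,4R)-4-(prop-2-yn-1-yloxy)pentan-2-ol | C[C@@H](O)C[C@@H](C)OCC#C
F7 | step 6 | (2R,4R)-4-({(4E)-5-[(2S)-5,5-dimethoxyoxolan-2-yl]pent-4-en-2-yn-1-yl}oxy)pentan-2-ol | C[C@@H](O)C[C@@H](C)OCC#C/C=C/[C@@H]1CCC(OC)(OC)O1
F8 | step 6 | (2R,4R)-4-{[(aS,4E)-5-[(2S)-5,5-dimethoxyoxolan-2-yl]penta-1,2,4-trien-1-yl]oxy}pentan-2-ol | [H]C(O[C@H](C)C[C@@H](C)O)=[C@]=C([H])/C=C/[C@@H]1CCC(OC)(OC)O1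
F9 | step 6 | (2R,4R)-4-{[(aR,4E)-5-[(2S)-5,5-dimethoxyoxolan-2-yl]penta-1,2,4-trien-1-yl]oxy}pentan-2-ol | [H]C(O[C@H](C)C[C@@H](C)O)=[C@@]=C([H])/C=C/[C@@H]1CCC(OC)(OC)O1
F0 | step 15 | none | none
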